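**Strategy.** The pyran ring is disconnected at the O1–C2 bond. C2 is benzylic to the B ring and para to the C4' hydroxyl, so a racemic, fully unprotected 1,3-diarylpropan-1-ol can lose water to a planar p-quinone methide; a chiral phosphoric acid then delivers the C8a phenol oxygen to C2. One operation closes the last ring, erases the carbinol configuration and funnels both enantiomers into the (2S)-flavan, which is the target itself. The carbinol arises from an 8-prenyldihydrocoumarin (scopoletin: hydrogenation, O-tert-prenylation, Claisen rearrangement) that is opened by a 2-prenyl-3,4-bis(methoxymethoxy)phenyllithium (from 4-bromocatechol), followed by MOM cleavage and borohydride reduction.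

Key step: step 9

Assumption: tert-butyl 2-methylbut-3-en-2-yl carbonate is taken as a catalogue reagent; the sense of induction of the phosphoric acid in step 9 cannot be predicted with certainty, so (R)-TRIP is written and its mirror image is to be used if a first run shows the 2R flavan in excess.

Step 1
Reactants: 1 scopoletin (7-hydroxy-6-methoxycoumarin)
Product: 2 7-hydroxy-6-methoxychroman-2-one
Conditions: H2 (1 atm), 10% Pd/C, AcOH, rt
Reagents that add atoms: none
Why: Heterogeneous hydrogenation should saturate only the conjugated C3=C4 bond of the coumarin, and it is placed first so that no prenyl alkene is yet present.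

Step 2
Reactants: 2 7-hydroxy-6-methoxychroman-2-one
Product: 3 6-methoxy-7-[(2-methylbut-3-en-2-yl)oxy]chroman-2-one
Conditions: tert-butyl 2-methylbut-3-en-2-yl carbonate, Pd(PPh3)4 (cat.), THF, 0 °C
Reagents that add atoms: tert-butyl 2-methylbut-3-en-2-yl carbonate, C=CC(C)(C)OC(=O)OC(C)(C)C
Why: Tsuji–Trost O-allylation under base-free conditions, in which the phenoxide should attack the more substituted terminus of the π-(1,1-dimethylallyl)palladium complex under kinetic control at low temperature, leaving the lactone untouched.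

Step 3
Reactants: 3 6-methoxy-7-[(2-methylbut-3-en-2-yl)oxy]chroman-2-one
Product: 5 7-hydroxy-6-methoxy-8-(3-methylbut-2-en-1-yl)chroman-2-one, via dienone 4 (not isolated)
Conditions: Eu(fod)3 (10 mol %), CHCl3, 60 °C
Reagents that add atoms: none
Why: Aromatic Claisen rearrangement, in which C8 is the only unsubstituted ortho position (C6 carries OMe), the [3,3] shift turns the 1,1-dimethylallyl ether into the linear prenyl group, and tautomerisation of 4 restores the phenol; Eu(III) catalysis keeps the temperature below that at which the ether fragments.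

Step 4
Reactants: 6 4-bromocatechol
Product: 7 4-bromo-1,2-bis(methoxymethoxy)benzene
Conditions: NaH, MOMCl, DMF, 0 °C → rt
Reagents that add atoms: chloromethyl methyl ether (MOMCl), COCCl
Why: Williamson etherification of both phenoxides gives MOM ethers that both protect the catechol and direct the following metalation.

Step 5
Reactants: 7 4-bromo-1,2-bis(methoxymethoxy)benzene
Product: 10 1-bromo-3,4-bis(methoxymethoxy)-2-(3-methylbut-2-en-1-yl)benzene, via aryllithium 8 (not isolated), via arylcopper 9 (not isolated)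
Conditions: LDA, THF, −78 °C; CuBr·SMe2, −78 °C; prenyl bromide, −78 → −20 °C
Reagents that add atoms: prenyl bromide (1-bromo-3-methylbut-2-ene), CC(C)=CCBr
Why: Directed ortho-lithiation followed by copper-mediated allylic substitution: LDA should remove the most acidic proton, between Br and OMOM, without bromine–lithium exchange, cupration at −78 °C forestalls loss of LiBr to an aryne, and the arylcopper attacks the unhindered primary carbon of prenyl bromide to give the linear prenyl group.

Step 6
Reactants: 5 7-hydroxy-6-methoxy-8-(3-methylbut-2-en-1-yl)chroman-2-one; 10 1-bromo-3,4-bis(methoxymethoxy)-2-(3-methylbut-2-en-1-yl)benzene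
Product: 13 1-[3,4-bis(methoxymethoxy)-2-(3-methylbut-2-en-1-yl)phenyl]-3-[2,4-dihydroxy-5-methoxy-3-(3-methylbut-2-en-1-yl)phenyl]propan-1-one, via lithium phenoxide 11 (not isolated), via aryllithium 12 (not isolated)
Conditions: 10, n-BuLi, THF, −78 °C; cannulated into 5 + LiHMDS (1.0 equiv), THF, −78 °C; AcOH, −78 °C → rt
Reagents that add atoms: none
Why: Bromine–lithium exchange and nucleophilic acyl substitution: aryllithium 12 should add once to the aryl-ester carbonyl of lactone 11 (phenol masked as its lithium salt), the ring opens to the ketone and the C8a phenoxide, and a second addition is held back by the low temperature and by the ortho-prenyl groups on both the nucleophile and the new ketone.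

Step 7
Reactants: 13 1-[3,4-bis(methoxymethoxy)-2-(3-methylbut-2-en-1-yl)phenyl]-3-[2,4-dihydroxy-5-methoxy-3-(3-methylbut-2-en-1-yl)phenyl]propan-1-one
Product: 14 1-[3,4-dihydroxy-2-(3-methylbut-2-en-1-yl)phenyl]-3-[2,4-dihydroxy-5-methoxy-3-(3-methylbut-2-en-1-yl)phenyl]propan-1-one
Conditions: conc. HCl (cat.), MeOH, 40 °C, short reaction time
Reagents that add atoms: none
Why: Acid-catalysed acetal exchange with methanol removes both MOM groups, and it is done at the ketone oxidation level, where no ionisable benzylic C–O bond exists and ring–chain tautomerism of the hydroxy ketone is of no consequence.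

Step 8
Reactants: 14 1-[3,4-dihydroxy-2-(3-methylbut-2-en-1-yl)phenyl]-3-[2,4-dihydroxy-5-methoxy-3-(3-methylbut-2-en-1-yl)phenyl]propan-1-one
Product: 15 rac-1-[3,4-dihydroxy-2-(3-methylbut-2-en-1-yl)phenyl]-3-[2,4-dihydroxy-5-methoxy-3-(3-methylbut-2-en-1-yl)phenyl]propan-1-ol
Conditions: NaBH4 (excess), THF/MeOH, 0 °C → rt; pH 7 buffer work-up; used crude under Ar
Reagents that add atoms: none
Why: Borohydride reduction of the aryl ketone should give the carbinol as the racemate, which is all the next step requires, and the neutral work-up without chromatography avoids premature ionisation of the p-hydroxybenzylic alcohol.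

Step 9
Reactants: 15 rac-1-[3,4-dihydroxy-2-(3-methylbut-2-en-1-yl)phenyl]-3-[2,4-dihydroxy-5-methoxy-3-(3-methylbut-2-en-1-yl)phenyl]propan-1-ol
Product: 17 (2S)-2-[3,4-dihydroxy-2-(3-methylbut-2-en-1-yl)phenyl]-6-methoxy-8-(3-methylbut-2-en-1-yl)chroman-7-ol, via p-quinone methide 16 (not isolated)
Conditions: (R)-TRIP [(R)-3,3'-bis(2,4,6-triisopropylphenyl)-BINOL hydrogen phosphate] (10 mol %), CH2Cl2/EtOAc, −20 °C, Ar
Reagents that add atoms: none
Why: Proposed new method: the phosphoric acid should ionise the C2 carbinol of either enantiomer of 15 (the C4' hydroxyl is para to it) to the planar p-quinone methide 16 and then deliver the C8a phenol to the methide carbon within a hydrogen-bonded complex (P=O to the phenol O–H, P–OH to the quinone methide carbonyl), so that both enantiomers converge on one configuration at C2. The closest known reaction type is the chiral-phosphoric-acid-catalysed enantioselective 1,6-addition of carbon, sulfur and nitrogen nucleophiles to p-quinone methides generated in situ from racemic p-hydroxybenzyl alcohols; an intramolecular phenol O–H addition that closes a chroman is to be regarded as untested. The pyran ring closes by 6-exo-trig oxa-1,6-conjugate addition, forming the O1–C2 bond. C2 is set by the catalyst alone, helped by the 2'-prenyl group, which should force the methide chain to the C6' side so that only one alkene geometry has to be discriminated. The step needs O- over C-alkylation and a catalysed path faster than the racemic background or re-ionisation of the product: only the C8a hydroxyl reaches C2 through a six-membered transition state, attack by C5 or by the 2'-prenyl alkene would need a strained five-membered ring, and a weak acid at low temperature should leave the aryl ether product and the prenyl groups alone.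

**Compound list**

1 | scopoletin (7-hydroxy-6-methoxy-2H-chromen-2-one) | COc1cc2ccc(=O)oc2cc1O | starting material
2 | 7-hydroxy-6-methoxychroman-2-one | COc1cc2CCC(=O)Oc2cc1O | intermediate
3 | 6-methoxy-7-[(2-methylbut-3-en-2-yl)oxy]chroman-2-one | COc1cc2CCC(=O)Oc2cc1OC(C)(C)C=C | intermediate
4 | 6-methoxy-8-(3-methylbut-2-en-1-yl)-3,4-dihydro-2H-chromene-2,7(8H)-dione (Claisen dienone) | COC1=CC2=C(OC(=O)CC2)C(CC=C(C)C)C1=O | intermediate
5 | 7-hydroxy-6-methoxy-8-(3-methylbut-2-en-1-yl)chroman-2-one | COc1cc2CCC(=O)Oc2c(CC=C(C)C)c1O | intermediate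
6 | 4-bromocatechol (4-bromobenzene-1,2-diol) | Oc1ccc(Br)cc1O | starting material
7 | 4-bromo-1,2-bis(methoxymethoxy)benzene | COCOc1ccc(Br)cc1OCOC | intermediate
8 | [6-bromo-2,3-bis(methoxymethoxy)phenyl]lithium | [Li]c1c(Br)ccc(OCOC)c1OCOC | intermediate
9 | [6-bromo-2,3-bis(methoxymethoxy)phenyl]copper(I) | [Cu]c1c(Br)ccc(OCOC)c1OCOC | intermediate
10 | 1-bromo-3,4-bis(methoxymethoxy)-2-(3-methylbut-2-en-1-yl)benzene | COCOc1ccc(Br)c(CC=C(C)C)c1OCOC | intermediate
11 | lithium 6-methoxy-8-(3-methylbut-2-en-1-yl)-2-oxochroman-7-olate | COc1cc2CCC(=O)Oc2c(CC=C(C)C)c1[O-].[Li+] | intermediate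
12 | [3,4-bis(methoxymethoxy)-2-(3-methylbut-2-en-1-yl)phenyl]lithium | [Li]c1ccc(OCOC)c(OCOC)c1CC=C(C)C | intermediate
13 | 1-[3,4-bis(methoxymethoxy)-2-(3-methylbut-2-en-1-yl)phenyl]-3-[2,4-dihydroxy-5-methoxy-3-(3-methylbut-2-en-1-yl)phenyl]propan-1-one | COCOc1ccc(C(=O)CCc2cc(OC)c(O)c(CC=C(C)C)c2O)c(CC=C(C)C)c1OCOC | intermediate
14 | 1-[3,4-dihydroxy-2-(3-methylbut-2-en-1-yl)phenyl]-3-[2,4-dihydroxy-5-methoxy-3-(3-methylbut-2-en-1-yl)phenyl]propan-1-one | COc1cc(CCC(=O)c2ccc(O)c(O)c2CC=C(C)C)c(O)c(CC=C(C)C)c1O | intermediate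
15 | rac-1-[3,4-dihydroxy-2-(3-methylbut-2-en-1-yl)phenyl]-3-[2,4-dihydroxy-5-methoxy-3-(3-methylbut-2-en-1-yl)phenyl]propan-1-ol (racemic) | COc1cc(CCC(O)c2ccc(O)c(O)c2CC=C(C)C)c(O)c(CC=C(C)C)c1O | intermediate
16 | 4-{3-[2,4-dihydroxy-5-methoxy-3-(3-methylbut-2-en-1-yl)phenyl]propylidene}-2-hydroxy-3-(3-methylbut-2-en-1-yl)cyclohexa-2,5-dien-1-one (p-quinone methide) | O=C1C=CC(=CCCc2cc(OC)c(O)c(CC=C(C)C)c2O)C(CC=C(C)C)=C1O | intermediate
17 | (2S)-2-[3,4-dihydroxy-2-(3-methylbut-2-en-1-yl)phenyl]-6-methoxy-8-(3-methylbut-2-en-1-yl)chroman-7-ol | COc1cc2c(c(CC=C(C)C)c1O)O[C@H](c1ccc(O)c(O)c1CC=C(C)C)CC2 | target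

**Route summary**

Total step count: 9. Longest linear sequence: 7 steps (1, 2, 3, 6, 7, 8, 9, from scopoletin).

**Steps most likely to fail**

Step 9 (labelled step). What may go wrong: insufficient facial discrimination in the oxa-1,6-addition, an uncatalysed racemic ring closure running alongside, or tautomerisation and oligomerisation of the quinone methide. Fallback with known chemistry, setting out from ketone 13 and replacing steps 7–9: Noyori-type asymmetric transfer hydrogenation (RuCl[(R,R)-TsDPEN](p-cymene), HCO2H/Et3N) should give (1R)-1-[3,4-bis(methoxymethoxy)-2-prenylphenyl]-3-[2,4-dihydroxy-5-methoxy-3-prenylphenyl]propan-1-ol F1. Mitsunobu etherification (PPh3, DIAD, THF, 0 °C) then closes the pyran ring through the C8a phenol with inversion at C2 to the (2S)-3',4'-bis(methoxymethyl) ether of the target F2. Brief methanolic HCl at rt removes the MOM groups, and the route comes back at target 17.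

Step 6. What may go wrong: double addition of the aryllithium to the opened ketone, or enolisation of the lactone in place of addition. Fallback, setting out from lactone 5: aminolysis with Me(MeO)NH·HCl/AlMe3 (CH2Cl2, 0 °C → rt) opens the ring to the Weinreb amide N-methoxy-N-methyl-3-[2,4-dihydroxy-5-methoxy-3-(3-methylbut-2-en-1-yl)phenyl]propanamide F3. Aryllithium 12 (excess, two equivalents being consumed by the phenols) at −78 °C should then stop at the chelated tetrahedral adduct, and work-up returns to the route at ketone 13.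

Step 7. What may go wrong: acid-induced cyclisation of a prenyl group onto a neighbouring phenol, or cyclodehydration of the hydroxy ketone during MOM cleavage. Fallback, setting out from 4-bromocatechol 6, with the catechol carried as fluoride-labile SEM ethers: NaH/SEMCl should give 4-bromo-1,2-bis{[2-(trimethylsilyl)ethoxy]methoxy}benzene F4. As in step 5, LDA gives the aryllithium [6-bromo-2,3-bis(SEM-oxy)phenyl]lithium F5, CuBr·SMe2 the arylcopper [6-bromo-2,3-bis(SEM-oxy)phenyl]copper(I) F6, and prenyl bromide the prenylated bromide 1-bromo-2-(3-methylbut-2-en-1-yl)-3,4-bis(SEM-oxy)benzene F7. As in step 6, n-BuLi gives the aryllithium [2-(3-methylbut-2-en-1-yl)-3,4-bis(SEM-oxy)phenyl]lithium F8, and addition to lithium phenoxide 11 gives the bis-SEM ketone F9. TBAF in DMPU/THF at 60 °C should then free both phenols without acid, and the route comes back at ketone 14.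

Further compounds
F1 | step 9 | (1R)-1-[3,4-bis(methoxymethoxy)-2-(3-methylbut-2-en-1-yl)phenyl]-3-[2,4-dihydroxy-5-methoxy-3-(3-methylbut-2-en-1-yl)phenyl]propan-1-ol | COCOc1ccc([C@H](O)CCc2cc(OC)c(O)c(CC=C(C)C)c2O)c(CC=C(C)C)c1OCOC
F2 | step 9 | (2S)-2-[3,4-bis(methoxymethoxy)-2-(3-methylbut-2-en-1-yl)phenyl]-6-methoxy-8-(3-methylbut-2-en-1-yl)chroman-7-ol | COc1cc2c(c(CC=C(C)C)c1O)O[C@H](c1ccc(OCOC)c(OCOC)c1CC=C(C)C)CC2
F3 | step 6 | N-methoxy-N-methyl-3-[2,4-dihydroxy-5-methoxy-3-(3-methylbut-2-en-1-yl)phenyl]propanamide | CON(C)C(=O)CCc1cc(OC)c(O)c(CC=C(C)C)c1O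
F4 | step 7 | 4-bromo-1,2-bis{[2-(trimethylsilyl)ethoxy]methoxy}benzene | C[Si](C)(C)CCOCOc1ccc(Br)cc1OCOCC[Si](C)(C)C
F5 | step 7 | [6-bromo-2,3-bis{[2-(trimethylsilyl)ethoxy]methoxy}phenyl]lithium | [Li]c1c(Br)ccc(OCOCC[Si](C)(C)C)c1OCOCC[Si](C)(C)C
F6 | step 7 | [6-bromo-2,3-bis{[2-(trimethylsilyl)ethoxy]methoxy}phenyl]copper(I) | [Cu]c1c(Br)ccc(OCOCC[Si](C)(C)C)c1OCOCC[Si](C)(C)C
F7 | step 7 | 1-bromo-2-(3-methylbut-2-en-1-yl)-3,4-bis{[2-(trimethylsilyl)ethoxy]methoxy}benzene | C[Si](C)(C)CCOCOc1ccc(Br)c(CC=C(C)C)c1OCOCC[Si](C)(C)C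
F8 | step 7 | [2-(3-methylbut-2-en-1-yl)-3,4-bis{[2-(trimethylsilyl)ethoxy]methoxy}phenyl]lithium | [Li]c1ccc(OCOCC[Si](C)(C)C)c(OCOCC[Si](C)(C)C)c1CC=C(C)C
F9 | step 7 | 1-[2-(3-methylbut-2-en-1-yl)-3,4-bis{[2-(trimethylsilyl)ethoxy]methoxy}phenyl]-3-[2,4-dihydroxy-5-methoxy-3-(3-methylbut-2-en-1-yl)phenyl]propan-1-one | C[Si](C)(C)CCOCOc1ccc(C(=O)CCc2cc(OC)c(O)c(CC=C(C)C)c2O)c(CC=C(C)C)c1OCOCC[Si](C)(C)C
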